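Numbering used throughout: the reduced unit has chromone numbering (O1, C2–C4, C4a, C5–C8, C8a); atoms of the aromatic chromone carry the suffix B.

## The problem

(+)-4'-Methoxyaquisinenone G (28) joins two 2-(2-arylethyl)chromones: an aromatic one (B) and one whose carbocycle C4a–C5–C6–C7–C8–C8a is saturated at C5–C8 and oxygenated on each of these four carbons. The catechol oxygens of the aromatic unit are bonded to C7 (O6B) and to C5 (O7B), so a seven-membered dioxepine spans C5 and C7 across C6. This forces both aryl ether bonds cis and axial, with the C6 and C8 hydroxyls trans to them (5R,6S,7R,8S). Only C5 can be left to the end, because O7B, once tied to C7 through the catechol, can reach C5 only on the face of the C7–O bond. C6, C7 and C8 must be set earlier, and since both halves are achiral the absolute configuration has to come from a reagent. The molecule tolerates little: C5 ionises easily (O1 stabilises the cation through C8a=C4a), the tetraoxygenated ring is two eliminations away from an aromatic chromone, any C6 carbonyl intermediate has hydroxy or aryloxy leaving groups in the β-position, and both pyranones are open to conjugate attack by hydride at C2. The feature that invites a short solution is that C5 and C8 are the carbons attached to C4a and C8a of the pyranone: the ring C4a–C5–C6–C7–C8–C8a is the formal Diels–Alder adduct of a pyranone 2,3-quinodimethane (C5=C4a–C8a=C8) and a C6=C7 alkene that already bears O6B. A quinodimethane oxygenated at C5 and C8 is the photoenol of a 3-formyl-2-(oxymethyl)-4-pyranone, and the hydroxyl it delivers sits on the very carbon that must later ionise.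

## Retrosynthesis

**Unmasking (28 ⇐ 27 ⇐ 26).** No skeletal bond is cut. The C6 acetate and C8 silyl ether of 26 are kept until the bridge exists, because a free C6 hydroxyl beside a C5 cation would invite a 1,2-hydride shift to a C6 ketone. The forward steps (fluoride, then methanolysis) need only spare the two aryl ethers.

**C5–O7B (26 ⇐ 24, through phenol 25).** Of the two aryl ether bonds, only the one at C5 can be made by ionisation, since a C7 cation has no support from O1. Cutting here also leaves C7–O6B as the tether that dictates the face of closure. The precursor 24 is a monocyclic cyclohexene with an open C5 hydroxyl and a MOM-protected O7B. The forward step asks acid to remove MOM, ionise C5 and let O7B close the seven-membered ring, with the C6 acetate shielding the opposite face.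

**C6–O (24 ⇐ 23).** The C6 oxygen is traced to a C6 acetyl group by Baeyer–Villiger oxidation with retention. A dienophile carrying oxygen on both carbons would be too electron-rich for an electron-rich dienol. The acetyl group activates the alkene, gives titanium a binding site, and is a latent hydroxyl. The oxidation must precede bridge closure, because an acetyl α-hydrogen at C6 would let a C5 cation collapse to an enone.

**C5–C6 and C7–C8 (23 ⇐ 13 + 21, through photodienol 22).** This is the central cut. Single-bond alternatives at C6–C7 or C7–C8 need the two halves joined by ether bonds first. The double cut divides the molecule into a pyranone aldehyde 13 and an aryloxyenone 21 of similar size, neither with a stereocentre. The forward reaction must form two C–C bonds and four stereocentres with regio-, endo- and facial control. The E-geometry of 21 supplies the trans C6/C7 relation, and the outward geometry of 22 the cis C5/C8 relation.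

**Enone 21 (⇐ 19 + 20; 19 ⇐ 18 ⇐ 17 ⇐ 14 + 15, through 16).** The enol ether C–O bond is cut to phenol 19 and but-3-yn-2-one (20). The MOM group on O7B comes from selective alkylation of the more acidic 7-hydroxyl of catechol 18. Compound 18 comes from demethylation of 17, the Claisen/cyclodehydration product of acetophenone 14 and ester 15 via diketone 16.

**Aldehyde 13 (⇐ 12 ⇐ 5 + 10, through 11).** The formyl group is taken from a thioester (12), so the aldehyde can be released by palladium and a silane. A carboxylic ester would need a hydride reagent, which attacks C2 of 3-acylpyranones. The pyranone is cut at C3–C4 and O1–C6 into β-keto thioester 5 and ynoyl chloride 10; the triketone 11 closes by itself. Chloride 10 comes from acid 9, made from aldehyde 6 by Corey–Fuchs homologation (7, acetylide 8) and carboxylation. Thioester 5 comes from the aldol of 1 (as enolate 3) with 2, giving 4, then oxidation.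

## Roads not taken

**Alternative 1:** The cut is C4a–C5, with the carbocycle traced to a sugar enol ether in which both aryl ether bonds already exist. The tetravalent titanium Lewis acid Ti(OiPr)Cl3 would ionise the anomeric C–O5 bond with retention of the aryloxy group, and the enolate carbon would close onto the cation to give ketone A1.
- Merits: all four stereocentres come from the chiral pool, and no ionisation at C5 is needed at the end. In absolute stereocontrol this road is better than the chosen one.
- Weak points: the substrate must hold a catechol across two sugar oxygens, possible only in the all-axial chair. After A1 the whole pyranone with its side chain must still be built on a ketone that has a β-aryloxy group, so every enolisation risks elimination. The benzyl ethers must then be removed without hydrogenolysis of the allylic C5–O and C8–O bonds.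
- Comparison: the chosen plan sets convergence and length against this (two complete halves, 16 steps, no enolisable ketone flanked by leaving groups). In return it accepts a photoreaction on an untested substrate class.

**Alternative 2:** The cut is C6–C7 inside a nine-membered catechol diether. A chiral secondary amine such as proline would form the C7=C8 enamine of the C8 ketone, which adds to the C6 aldehyde and closes carbocycle and dioxepine at once to give A2.
- Merits: the C6 hydroxyl arises directly, so no Baeyer–Villiger step is needed, and A2 is one reduction from the target. The endgame is shorter than the chosen one.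
- Weak points: the substrate needs C5 already set at an ionisable position α to an aldehyde, and a medium ring made by two aryl ether bonds. The ketone is an α-aryloxy acylpyranone, slow to form an enamine and prone to lose aryloxide. The C8 reduction must then be trans-selective.
- Comparison: the chosen plan moves the difficulty into one cycloaddition between simple partners; the precursor of A2 would cost more steps than both of those partners together.

**Alternative 3:** The cut is C7–C8. Divalent chromium (CrCl2) with Me3SiI and a chiral sulfonamide ligand would open a vinyl benzodioxole acetal to an aryloxyallyl chromium species that adds to the C8 aldehyde, giving A3 with free O7B.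
- Merits: the cyclic transition state should give the trans C7/C8 relation. The C5=C6 alkene left in A3 allows epoxidation and intramolecular opening at C5 by O7B with clean inversion, a more reliable way to set C5 than the ionisation used here.
- Weak points: only an electronic bias decides which acetal C–O bond breaks. Asymmetric chromium allylation is established for intermolecular allyl halides, not for acetal-derived oxyallyl reagents. A3 is a dihydroarene with two leaving groups, one elimination from an aromatic chromone.
- Comparison: the chosen plan never passes through a dihydroarene and forms two C–C bonds in its key step; it gives up the cleaner control at C5.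

Key step: step 12

Assumption: the sense of induction of a titanium TADDOLate on a pyranone dienol cannot be derived with certainty; (R,R)-TADDOL is written for attack on the C5-Re/C8-Si face of 22, and the equally available (S,S)-ligand replaces it if the opposite face proves open.

## Route

Step 1
Reactants: 1 S-ethyl ethanethioate; 2 [(tert-butyldimethylsilyl)oxy]acetaldehyde
Product: 4 rac-S-ethyl 4-[(tert-butyldimethylsilyl)oxy]-3-hydroxybutanethioate, via lithium enolate 3 (not isolated)
Conditions: LiN(iPr)2 (LDA), THF, −78 °C; then 2, −78 °C; aq. NH4Cl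
Reagents that add atoms: none
Why: Aldol addition of a preformed lithium thioester enolate to an aldehyde; the new carbinol centre is racemic and is removed in step 2.

Step 2
Reactants: 4 rac-S-ethyl 4-[(tert-butyldimethylsilyl)oxy]-3-hydroxybutanethioate
Product: 5 S-ethyl 4-[(tert-butyldimethylsilyl)oxy]-3-oxobutanethioate
Conditions: Dess–Martin periodinane, NaHCO3, CH2Cl2, 0 °C → rt
Reagents that add atoms: none
Why: Dess–Martin oxidation of a secondary alcohol under buffered, non-basic conditions; thioester and silyl ether are not affected.

Step 3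
Reactants: 6 3-(4-methoxyphenyl)propanal
Product: 7 1-(4,4-dibromobut-3-en-1-yl)-4-methoxybenzene
Conditions: CBr4, PPh3, CH2Cl2, 0 °C
Reagents that add atoms: carbon tetrabromide, BrC(Br)(Br)Br
Why: First stage of the Corey–Fuchs homologation (dibromomethylenation of an aliphatic aldehyde); the anisole ring is inert.

Step 4
Reactants: 7 1-(4,4-dibromobut-3-en-1-yl)-4-methoxybenzene
Product: 9 5-(4-methoxyphenyl)pent-2-ynoic acid, via lithium acetylide 8 (not isolated)
Conditions: n-BuLi (2.1 equiv), THF, −78 → 0 °C; then CO2 (g), −78 °C → rt; aq. HCl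
Reagents that add atoms: carbon dioxide, O=C=O
Why: Second stage of the Corey–Fuchs sequence: bromine–lithium exchange and 1,2-shift give the acetylide, which CO2 carboxylates.

Step 5
Reactants: 9 5-(4-methoxyphenyl)pent-2-ynoic acid
Product: 10 5-(4-methoxyphenyl)pent-2-ynoyl chloride
Conditions: (COCl)2, Me2NCHO (cat.), CH2Cl2, 0 °C → rt; concentrate, use crude
Reagents that add atoms: oxalyl chloride, O=C(Cl)C(=O)Cl
Why: Vilsmeier-type acid chloride formation under neutral conditions, mild enough for a 2-alkynoic acid.

Step 6
Reactants: 5 S-ethyl 4-[(tert-butyldimethylsilyl)oxy]-3-oxobutanethioate; 10 5-(4-methoxyphenyl)pent-2-ynoyl chloride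
Product: 12 S-ethyl 2-{[(tert-butyldimethylsilyl)oxy]methyl}-6-[2-(4-methoxyphenyl)ethyl]-4-oxo-4H-pyran-3-carbothioate, via triketone 11 (not isolated)
Conditions: MgCl2, Et3N, MeCN, 0 °C → rt; then 40 °C
Reagents that add atoms: none
Why: Magnesium-mediated C-acylation of a 1,3-dicarbonyl compound gives triketone 11, whose ketone enol oxygen adds to the ynone in a 6-endo-dig oxa-Michael closure, the classical 4-pyranone synthesis from alkynoyl chlorides and β-keto esters. The ketone and not the thioester carbonyl supplies the ring oxygen because it is the enolised one.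

Step 7
Reactants: 12 S-ethyl 2-{[(tert-butyldimethylsilyl)oxy]methyl}-6-[2-(4-methoxyphenyl)ethyl]-4-oxo-4H-pyran-3-carbothioate
Product: 13 2-{[(tert-butyldimethylsilyl)oxy]methyl}-6-[2-(4-methoxyphenyl)ethyl]-4-oxo-4H-pyran-3-carbaldehyde
Conditions: Et3SiH, 10% Pd/C (cat.), acetone, rt
Reagents that add atoms: none
Why: Fukuyama reduction: zerovalent palladium inserts into the C–S bond and silicon delivers hydride, so no nucleophilic hydride meets the pyranone carbonyl or its C2 position.

Step 8
Reactants: 14 1-(2-hydroxy-4,5-dimethoxyphenyl)ethanone; 15 ethyl 3-phenylpropanoate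
Product: 17 6,7-dimethoxy-2-(2-phenylethyl)-4H-chromen-4-one, via diketone 16 (not isolated)
Conditions: NaH, THF, reflux; then conc. HCl, MeOH, reflux
Reagents that add atoms: none
Why: Claisen condensation of the acetophenone enolate with the ester gives the β-diketone, and acid closes it by cyclodehydration, the standard route to 2-(2-phenylethyl)chromones.

Step 9
Reactants: 17 6,7-dimethoxy-2-(2-phenylethyl)-4H-chromen-4-one
Product: 18 6,7-dihydroxy-2-(2-phenylethyl)-4H-chromen-4-one
Conditions: BBr3 (excess), CH2Cl2, −78 °C → rt; then MeOH/H2O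
Reagents that add atoms: none
Why: Lewis-acid cleavage of both aryl methyl ethers with BBr3; the chromone core is stable to it.

Step 10
Reactants: 18 6,7-dihydroxy-2-(2-phenylethyl)-4H-chromen-4-one
Product: 19 6-hydroxy-7-(methoxymethoxy)-2-(2-phenylethyl)-4H-chromen-4-one
Conditions: MeOCH2Cl (1.05 equiv), K2CO3 (1.0 equiv), acetone, 0 °C
Reagents that add atoms: chloromethyl methyl ether, COCCl
Why: Williamson-type alkylation of the more acidic phenol: the 7-hydroxyl is para to the carbonyl-bearing C4a and is ionised first by one equivalent of weak base, as in the 7-selective alkylation of 6,7-dihydroxycoumarins and flavones.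

Step 11
Reactants: 19 6-hydroxy-7-(methoxymethoxy)-2-(2-phenylethyl)-4H-chromen-4-one; 20 but-3-yn-2-one
Product: 21 (E)-4-{[7-(methoxymethoxy)-4-oxo-2-(2-phenylethyl)-4H-chromen-6-yl]oxy}but-3-en-2-one
Conditions: 1,4-diazabicyclo[2.2.2]octane (DABCO, 10 mol %), CH2Cl2, 0 °C → rt
Reagents that add atoms: none
Why: Amine-catalysed oxa-Michael addition of a phenol to an ynone; the intermediate protonates to the thermodynamically favoured E-enol ether.

Step 12
Reactants: 13 2-{[(tert-butyldimethylsilyl)oxy]methyl}-6-[2-(4-methoxyphenyl)ethyl]-4-oxo-4H-pyran-3-carbaldehyde; 21 (E)-4-{[7-(methoxymethoxy)-4-oxo-2-(2-phenylethyl)-4H-chromen-6-yl]oxy}but-3-en-2-one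
Product: 23 (5R,6S,7R,8S)-6-acetyl-8-[(tert-butyldimethylsilyl)oxy]-5-hydroxy-2-[2-(4-methoxyphenyl)ethyl]-7-{[7-(methoxymethoxy)-4-oxo-2-(2-phenylethyl)-4H-chromen-6-yl]oxy}-5,6,7,8-tetrahydro-4H-chromen-4-one, via photodienol 22 (not isolated)
Conditions: Ti(OiPr)4 (2 equiv), (R,R)-TADDOL (2.2 equiv), toluene, degassed, hν (365 nm LED), 10–20 °C
Reagents that add atoms: none
Why: Proposed new method: n,π* excitation of the formyl group of 13 should trigger 1,5-hydrogen transfer from the adjacent CH2OTBS group and give the long-lived dienol 22 with OH and OTBS both outward, which titanium captures as a dienolate chelated between O5 and the C4 carbonyl; the closest known reaction type is the Ti(OiPr)4/chiral-diol-promoted photoenolisation/Diels–Alder reaction of 2-alkylbenzaldehydes with enones, and a 4-pyranone aldehyde has not been used in it. The carbocycle closes by an intermolecular suprafacial [4+2] cycloaddition that forms C5–C6 and C7–C8 on one face of the diene and restores the pyranone. Regiochemistry follows from polarisation: the O–Ti donor at C5 and ring oxygen O1 on C8a both raise the coefficient at C8, which bonds to the β-carbon C7 of the enone, and the same titanium centre binds the acetyl oxygen so that the acyl-bearing carbon is delivered to C5. This template also enforces the endo transition state, which places acetyl cis to the C5 hydroxyl and the C8 silyloxy group (C5, C6, C8), while the E-geometry of 21 becomes the trans relation of acetyl and aryloxy (C7). The outward geometry of both oxygens in 22 fixes C5–OH and C8–OTBS cis. Absolute configuration at all four centres comes from the complex Ti(OiPr)2[(R,R)-TADDOLate], which must leave the C5-Re/C8-Si face of 22 open. The step needs selective excitation of 13 beside the chromone of 21, regio-, endo- and facial selectivity, and retention of the enone geometry; the chelating C4 carbonyl, present only in a pyranone aldehyde, is the substrate feature relied on for a rigid titanium complex.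

Step 13
Reactants: 23 (5R,6S,7R,8S)-6-acetyl-8-[(tert-butyldimethylsilyl)oxy]-5-hydroxy-2-[2-(4-methoxyphenyl)ethyl]-7-{[7-(methoxymethoxy)-4-oxo-2-(2-phenylethyl)-4H-chromen-6-yl]oxy}-5,6,7,8-tetrahydro-4H-chromen-4-one
Product: 24 (5S,6S,7R,8S)-8-[(tert-butyldimethylsilyl)oxy]-5-hydroxy-2-[2-(4-methoxyphenyl)ethyl]-7-{[7-(methoxymethoxy)-4-oxo-2-(2-phenylethyl)-4H-chromen-6-yl]oxy}-4-oxo-5,6,7,8-tetrahydro-4H-chromen-6-yl acetate
Conditions: mCPBA, NaHCO3, CH2Cl2, 0 °C → rt
Reagents that add atoms: 3-chloroperoxybenzoic acid, O=C(OO)c1cccc(Cl)c1
Why: Baeyer–Villiger oxidation: the secondary ring carbon migrates in preference to methyl and with retention, so C6–O replaces C6–acetyl on the same face. The push–pull double bonds of both pyranones are too electron-poor to be epoxidised, and the buffered medium avoids β-elimination of the aryloxy group.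

Step 14
Reactants: 24 (5S,6S,7R,8S)-8-[(tert-butyldimethylsilyl)oxy]-5-hydroxy-2-[2-(4-methoxyphenyl)ethyl]-7-{[7-(methoxymethoxy)-4-oxo-2-(2-phenylethyl)-4H-chromen-6-yl]oxy}-4-oxo-5,6,7,8-tetrahydro-4H-chromen-6-yl acetate
Product: 26 (5R,6S,7R,8S)-6-O-acetyl-8-O-(tert-butyldimethylsilyl) derivative of 28 (dioxepine closed: C5–O7B and C7–O6B), via phenol 25 (not isolated)
Conditions: CF3CO2H, CH2Cl2 (high dilution), 0 °C → rt
Reagents that add atoms: none
Why: Acidolysis of the aryl MOM ether frees O7B, and the C5 hydroxyl, whose cation is stabilised through O1 as an oxocarbenium ion, ionises (SN1) and is captured by O7B in a 7-membered ring closure. O7B is held below the ring by the C7–O6B link and the C6 acetate shields the upper face through an acetoxonium ion, so the new C5–O bond forms cis to C7–O and trans to C6–OAc, inverting C5. C8 does not ionise because its cation has no support from O1.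

Step 15
Reactants: 26 (5R,6S,7R,8S)-6-O-acetyl-8-O-(tert-butyldimethylsilyl) derivative of 28
Product: 27 (5R,6S,7S,8S)-6-O-acetyl derivative of 28 (free C8 hydroxyl; the C7 descriptor changes by the sequence rule only)
Conditions: HF·pyridine, pyridine, THF, 0 °C → rt
Reagents that add atoms: none
Why: Fluoride cleavage of a secondary silyl ether under buffered, weakly acidic conditions that leave the acetate and both aryl ethers untouched.

Step 16
Reactants: 27 (5R,6S,7S,8S)-6-O-acetyl derivative of 28
Product: 28 (+)-4'-methoxyaquisinenone G, (5R,6S,7R,8S)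
Conditions: K2CO3 (cat.), MeOH, 0 °C
Reagents that add atoms: none
Why: Base-catalysed transesterification (Zemplén-type deacetylation) at low temperature; no stereocentre is involved.

## Compound list

1 | S-ethyl ethanethioate | CCSC(C)=O | starting material
2 | [(tert-butyldimethylsilyl)oxy]acetaldehyde | CC(C)(C)[Si](C)(C)OCC=O | starting material
3 | lithium 1-(ethylsulfanyl)ethen-1-olate (enolate of 1) | [Li]OC(=C)SCC | intermediate
4 | rac-S-ethyl 4-[(tert-butyldimethylsilyl)oxy]-3-hydroxybutanethioate | CCSC(=O)CC(O)CO[Si](C)(C)C(C)(C)C | intermediate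
5 | S-ethyl 4-[(tert-butyldimethylsilyl)oxy]-3-oxobutanethioate | CCSC(=O)CC(=O)CO[Si](C)(C)C(C)(C)C | intermediate
6 | 3-(4-methoxyphenyl)propanal | COc1ccc(CCC=O)cc1 | starting material
7 | 1-(4,4-dibromobut-3-en-1-yl)-4-methoxybenzene | COc1ccc(CCC=C(Br)Br)cc1 | intermediate
8 | [4-(4-methoxyphenyl)but-1-yn-1-yl]lithium | [Li]C#CCCc1ccc(OC)cc1 | intermediate
9 | 5-(4-methoxyphenyl)pent-2-ynoic acid | COc1ccc(CCC#CC(=O)O)cc1 | intermediate
10 | 5-(4-methoxyphenyl)pent-2-ynoyl chloride | COc1ccc(CCC#CC(=O)Cl)cc1 | intermediate
11 | S-ethyl 2-{[(tert-butyldimethylsilyl)oxy]acetyl}-7-(4-methoxyphenyl)-3-oxohept-4-ynethioate | CCSC(=O)C(C(=O)CO[Si](C)(C)C(C)(C)C)C(=O)C#CCCc1ccc(OC)cc1 | intermediate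
12 | S-ethyl 2-{[(tert-butyldimethylsilyl)oxy]methyl}-6-[2-(4-methoxyphenyl)ethyl]-4-oxo-4H-pyran-3-carbothioate | CCSC(=O)c1c(CO[Si](C)(C)C(C)(C)C)oc(CCc2ccc(OC)cc2)cc1=O | intermediate
13 | 2-{[(tert-butyldimethylsilyl)oxy]methyl}-6-[2-(4-methoxyphenyl)ethyl]-4-oxo-4H-pyran-3-carbaldehyde | COc1ccc(CCc2cc(=O)c(C=O)c(CO[Si](C)(C)C(C)(C)C)o2)cc1 | intermediate
14 | 1-(2-hydroxy-4,5-dimethoxyphenyl)ethanone | CC(=O)c1cc(OC)c(OC)cc1O | starting material
15 | ethyl 3-phenylpropanoate | CCOC(=O)CCc1ccccc1 | starting material
16 | 1-(2-hydroxy-4,5-dimethoxyphenyl)-5-phenylpentane-1,3-dione | COc1cc(O)c(C(=O)CC(=O)CCc2ccccc2)cc1OC | intermediate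
17 | 6,7-dimethoxy-2-(2-phenylethyl)-4H-chromen-4-one | COc1cc2oc(CCc3ccccc3)cc(=O)c2cc1OC | intermediate
18 | 6,7-dihydroxy-2-(2-phenylethyl)-4H-chromen-4-one | O=c1cc(CCc2ccccc2)oc2cc(O)c(O)cc12 | intermediate
19 | 6-hydroxy-7-(methoxymethoxy)-2-(2-phenylethyl)-4H-chromen-4-one | COCOc1cc2oc(CCc3ccccc3)cc(=O)c2cc1O | intermediate
20 | but-3-yn-2-one | CC(=O)C#C | starting material
21 | (E)-4-{[7-(methoxymethoxy)-4-oxo-2-(2-phenylethyl)-4H-chromen-6-yl]oxy}but-3-en-2-one | CC(=O)/C=C/Oc1cc2c(=O)cc(CCc3ccccc3)oc2cc1OCOC | intermediate
22 | (2Z,3Z)-2-{[(tert-butyldimethylsilyl)oxy]methylidene}-3-(hydroxymethylidene)-6-[2-(4-methoxyphenyl)ethyl]-2,3-dihydro-4H-pyran-4-one (photodienol, both oxygens outward) | O/C=C1\C(=O)C=C(CCc2ccc(OC)cc2)O/C1=C\O[Si](C)(C)C(C)(C)C | intermediate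
23 | (5R,6S,7R,8S)-6-acetyl-8-[(tert-butyldimethylsilyl)oxy]-5-hydroxy-2-[2-(4-methoxyphenyl)ethyl]-7-{[7-(methoxymethoxy)-4-oxo-2-(2-phenylethyl)-4H-chromen-6-yl]oxy}-5,6,7,8-tetrahydro-4H-chromen-4-one | COc1ccc(CCc2cc(=O)c3c(o2)[C@@H](O[Si](C)(C)C(C)(C)C)[C@H](Oc2cc4c(=O)cc(CCc5ccccc5)oc4cc2OCOC)[C@@H](C(C)=O)[C@H]3O)cc1 | intermediate
24 | (5S,6S,7R,8S)-8-[(tert-butyldimethylsilyl)oxy]-5-hydroxy-2-[2-(4-methoxyphenyl)ethyl]-7-{[7-(methoxymethoxy)-4-oxo-2-(2-phenylethyl)-4H-chromen-6-yl]oxy}-4-oxo-5,6,7,8-tetrahydro-4H-chromen-6-yl acetate | COc1ccc(CCc2cc(=O)c3c(o2)[C@@H](O[Si](C)(C)C(C)(C)C)[C@H](Oc2cc4c(=O)cc(CCc5ccccc5)oc4cc2OCOC)[C@@H](OC(C)=O)[C@H]3O)cc1 | intermediate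
25 | (5S,6S,7R,8S)-8-[(tert-butyldimethylsilyl)oxy]-5-hydroxy-7-{[7-hydroxy-4-oxo-2-(2-phenylethyl)-4H-chromen-6-yl]oxy}-2-[2-(4-methoxyphenyl)ethyl]-4-oxo-5,6,7,8-tetrahydro-4H-chromen-6-yl acetate | COc1ccc(CCc2cc(=O)c3c(o2)[C@@H](O[Si](C)(C)C(C)(C)C)[C@H](Oc2cc4c(=O)cc(CCc5ccccc5)oc4cc2O)[C@@H](OC(C)=O)[C@H]3O)cc1 | intermediate
26 | (5R,6S,7R,8S)-6-O-acetyl-8-O-(tert-butyldimethylsilyl) derivative of 28 (C5–O7B and C7–O6B dioxepine) | COc1ccc(CCc2cc(=O)c3c(o2)[C@@H](O[Si](C)(C)C(C)(C)C)[C@@H]2Oc4cc5c(=O)cc(CCc6ccccc6)oc5cc4O[C@H]3[C@@H]2OC(C)=O)cc1 | intermediate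
27 | (5R,6S,7S,8S)-6-O-acetyl derivative of 28 | COc1ccc(CCc2cc(=O)c3c(o2)[C@@H](O)[C@@H]2Oc4cc5c(=O)cc(CCc6ccccc6)oc5cc4O[C@H]3[C@@H]2OC(C)=O)cc1 | intermediate
28 | (+)-4'-methoxyaquisinenone G: (5R,6S,7R,8S)-6,8-dihydroxy-2-[2-(4-methoxyphenyl)ethyl]-5,6,7,8-tetrahydrochromone with C5 bonded to O7 and C7 bonded to O6 of 6,7-dioxy-2-(2-phenylethyl)chromone | COc1ccc(CCc2cc(=O)c3c(o2)[C@@H](O)[C@@H]2Oc4cc5c(=O)cc(CCc6ccccc6)oc5cc4O[C@H]3[C@@H]2O)cc1 | target

## Step count and risks

Total: 16 steps. Longest linear sequence: 10 steps (3, 4, 5, 6, 7, 12, 13, 14, 15, 16).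

**Step 12 (key step, proposed new method).**
- What may go wrong: photoenolisation may be inefficient, because the pyranone aldehyde can relax through a π,π* state or the chromone of 21 can absorb the light. The enone may photo-isomerise, which would erode the trans C6/C7 relation. Regio- or facial selectivity may be poor on a substrate with several titanium-binding carbonyls.
- Fallback: generate the same diene in the ground state, using known chemistry. Soft enolisation of 13 with Et3SiOTf/Et3N should give the bis(silyloxy) diene F1. A thermal Diels–Alder reaction of this 1,4-dioxygenated diene with 21 in toluene at 60–80 °C should give the racemic 5-O-triethylsilyl ether of 23, F2. Buffered HF·pyridine at 0 °C would cleave the triethylsilyl ether selectively, and the racemate would be resolved by preparative chromatography on a chiral stationary phase. The fallback sets out from 13 and 21 and returns at 23.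

**Step 14.**
- What may go wrong: the C5 cation may lose a proton and start aromatisation of the ring, or be captured intermolecularly before the seven-membered ring closes. Partial loss of the C8 silyl ether would be harmless, since step 15 removes it anyway.
- Fallback: replace ionisation by displacement. From 24, Me3SiOTf/2,2'-bipyridyl followed by water would remove the aryl MOM ether without Brønsted acid, giving phenol 25 as an isolated compound. A Mitsunobu etherification (PPh3, diisopropyl azodicarboxylate, toluene, high dilution) would then close C5–O7B with inversion and return to the route at 26.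

**Step 13.**
- What may go wrong: migration of the C6 carbon may be slow, since it carries two β-oxygen substituents. Retro-aldol cleavage of the β-hydroxy ketone, β-elimination of the aryloxy group, or oxidation of the anisole ring could then compete.
- Fallback: oxidise after ring closure. From 23, MOM removal with Me3SiOTf/2,2'-bipyridyl then water would give the phenol ketone F3. Mitsunobu closure (PPh3, diisopropyl azodicarboxylate) would give the bridged methyl ketone F4, which has neither a free β-hydroxyl nor an acid-labile group. A more forcing Baeyer–Villiger oxidation (CF3CO3H, Na2HPO4, CH2Cl2) would then be possible and would return to the route at 26.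

**Step 10.**
- What may go wrong: poor site selectivity between the two phenols, or double alkylation.
- Fallback: differentiate by deacylation instead of alkylation. From 18, Ac2O/pyridine would give the diacetate F5. Thiophenol and imidazole in N-methylpyrrolidone would remove the more labile 7-acetate, a known selectivity in acetylated flavones, giving the 6-acetoxy-7-hydroxy chromone F6. MeOCH2Cl/iPr2NEt would give the 6-acetoxy-7-(methoxymethoxy) chromone F7, and K2CO3/MeOH would return to the route at 19.

## Further compounds

F1 | step 12 | (2Z,3Z)-2-{[(tert-butyldimethylsilyl)oxy]methylidene}-3-{[(triethylsilyl)oxy]methylidene}-6-[2-(4-methoxyphenyl)ethyl]-2,3-dihydro-4H-pyran-4-one | CC[Si](CC)(CC)O/C=C1\C(=O)C=C(CCc2ccc(OC)cc2)O/C1=C\O[Si](C)(C)C(C)(C)C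
F2 | step 12 | 5-O-triethylsilyl ether of 23 (racemic; one enantiomer drawn) | COc1ccc(CCc2cc(=O)c3c(o2)[C@@H](O[Si](C)(C)C(C)(C)C)[C@H](Oc2cc4c(=O)cc(CCc5ccccc5)oc4cc2OCOC)[C@@H](C(C)=O)[C@H]3O[Si](CC)(CC)CC)cc1
F0 | step 14 | none | none
F3 | step 13 | 23 lacking the MOM group (free 7-hydroxyl on the aromatic chromone) | COc1ccc(CCc2cc(=O)c3c(o2)[C@@H](O[Si](C)(C)C(C)(C)C)[C@H](Oc2cc4c(=O)cc(CCc5ccccc5)oc4cc2O)[C@@H](C(C)=O)[C@H]3O)cc1
F4 | step 13 | 6-acetyl analogue of 26 (bridged methyl ketone) | COc1ccc(CCc2cc(=O)c3c(o2)[C@@H](O[Si](C)(C)C(C)(C)C)[C@@H]2Oc4cc5c(=O)cc(CCc6ccccc6)oc5cc4O[C@H]3[C@@H]2C(C)=O)cc1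
F5 | step 10 | 4-oxo-2-(2-phenylethyl)-4H-chromene-6,7-diyl diacetate | CC(=O)Oc1cc2oc(CCc3ccccc3)cc(=O)c2cc1OC(C)=O
F6 | step 10 | 7-hydroxy-4-oxo-2-(2-phenylethyl)-4H-chromen-6-yl acetate | CC(=O)Oc1cc2c(=O)cc(CCc3ccccc3)oc2cc1O
F7 | step 10 | 7-(methoxymethoxy)-4-oxo-2-(2-phenylethyl)-4H-chromen-6-yl acetate | CC(=O)Oc1cc2c(=O)cc(CCc3ccccc3)oc2cc1OCOC
A1 | alternative 1 | bridged bicyclic C8a ketone with both aryl ether bonds and 6,8-dibenzyl ethers | O=C1[C@@H](OCc6ccccc6)[C@@H]2Oc3cc4c(=O)cc(CCc5ccccc5)oc4cc3O[C@H](C1)[C@@H]2OCc6ccccc6
A2 | alternative 2 | bridged 6-hydroxy-8-ketone (8-oxo analogue of 28) | COc1ccc(CCc2cc(=O)c3c(o2)C(=O)[C@@H]2Oc4cc5c(=O)cc(CCc6ccccc6)oc5cc4O[C@H]3[C@@H]2O)cc1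
A3 | alternative 3 | trans-7-aryloxy-8-hydroxy-7,8-dihydrochromone with free O7B phenol | COc1ccc(CCc2cc(=O)c3c(o2)[C@@H](O)[C@H](Oc2cc4c(=O)cc(CCc5ccccc5)oc4cc2O)C=C3)cc1
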